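**Retrosynthetic overview**

1. Target ⇒ macrocyclic bis(quinolizinium) salt: C9 and C9a of both halves come from one enantioselective pyridinium hydrogenation, C1 and C3 from base equilibration.
2. Bis(quinolizinium) ⇒ key disconnection of both N5–C4 bonds: intramolecular aza-Michael addition of each pyridine nitrogen to a C1-tethered isopropenyl ketone, which closes ring B and activates ring A for reduction.
3. Bis(isopropenyl ketone) ⇒ C1–C2 acylation of a head-to-tail [6.6](2,3)pyridinophane with a methacrylic Weinreb amide.
4. Pyridinophane ⇒ cyclodimerisation of 3-(5-chloropentyl)-2-methylpyridine ⇒ B-alkyl Suzuki coupling of 3-bromo-2-methylpyridine with 5-chloropent-1-ene.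
5. Ring order: pyridine rings (bought) → 16-membered carbocycle → ring B of each quinolizine (C–N) → saturation of ring A.

Assumption: locants follow quinolizine numbering in each half (C1, C2 = C=O, C3 = CMe, C4, N5, C6–C9, C9a), and the ligand enantiomer in step 5 is chosen to give the (9S,9aR) series.

**Route**

Step 1
Reactants: 1 3-bromo-2-methylpyridine; 2 5-chloropent-1-ene
Product: 4 3-(5-chloropentyl)-2-methylpyridine, via B-(5-chloropentyl)-9-borabicyclo[3.3.1]nonane 3 (not isolated)
Conditions: 2, 9-BBN (1.0 equiv), THF, 0 → 23 °C; then 1, Pd(dppf)Cl2 (3 mol%), aq. K3PO4 (3 equiv), THF/DMF, 60 °C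
Reagents that add atoms: none
Why: Anti-Markovnikov hydroboration of the terminal alkene followed by B-alkyl Suzuki–Miyaura coupling with the 3-bromopyridine is reliable and leaves the primary alkyl chloride untouched; no stereocentre is formed.

Step 2
Reactants: 4 3-(5-chloropentyl)-2-methylpyridine (2 molecules)
Product: 7 head-to-tail [6.6](2,3)pyridinophane, via picolyllithium 5 (not isolated), via lithiated linear dimer 6 (not isolated)
Conditions: LDA (LiN(i-Pr)2, 1.05 equiv), THF (0.02 M), −78 °C, 30 min; then −78 → 23 °C over 12 h
Reagents that add atoms: none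
Why: Lateral lithiation removes only the azaallylic 2-methyl proton and the picolyllithium displaces primary chloride (SN2), so the only cyclic dimer possible is head-to-tail; monomer closure needs an eight-membered transition state onto a planar azaallyl anion, so complete metalation followed by warming at moderate dilution should favour the 16-membered ring (expected 25–35%).

Step 3
Reactants: 8 methacryloyl chloride; 9 N,O-dimethylhydroxylamine hydrochloride
Product: 10 N-methoxy-N-methylmethacrylamide
Conditions: K2CO3 (1.2 equiv), CH2Cl2/H2O, BHT (trace), 0 → 23 °C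
Reagents that add atoms: none
Why: Schotten–Baumann N-acylation gives the Weinreb amide cleanly; no stereocentre is formed.

Step 4
Reactants: 7 head-to-tail [6.6](2,3)pyridinophane; 10 N-methoxy-N-methylmethacrylamide (2 molecules)
Product: 15 macrocyclic bis(3-methyl-2-oxo-1,2,3,4-tetrahydroquinolizin-5-ium) dibromide, via dilithio pyridinophane 11 (not isolated), via bis(lithium hemiaminal) 12 (not isolated), via bis(isopropenyl ketone) 13 (not isolated), via bis(vinylogous amide) 14 (not isolated)
Conditions: LDA (2.3 equiv), THF, −78 → −30 °C; 10 (2.5 equiv), −78 → −20 °C; AcOH, MeOH, 50 °C; aq. NaHCO3 wash; HBr (2.05 equiv), MeOH, 0 °C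
Reagents that add atoms: hydrogen bromide, Br
Why: Lateral lithiation of both azaallylic CH2 groups and Weinreb ketone synthesis give the bis(isopropenyl ketone) without over-addition, and on acidification each pyridine nitrogen adds to its tethered enone (intramolecular 6-endo aza-Michael addition, the C–N bond that closes ring B and makes the pyridinium), driven by formation of the vinylogous amide and then the salt; the C1 and C3 centres formed here are unselective but epimerisable.

Step 5
Reactants: 15 macrocyclic bis(3-methyl-2-oxo-1,2,3,4-tetrahydroquinolizin-5-ium) dibromide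
Product: 17 CNP0268544.6 (target), via bis(hydrobromide) 16 (not isolated)
Conditions: [Ir(cod)Cl]2 (2.5 mol%), SegPhos (5.5 mol%, the enantiomer that delivers 9S,9aR), H2 (50 bar), CH2Cl2/i-PrOH 4:1, 40 °C, 36 h; then K2CO3 (4 equiv), MeOH, 23 °C, 12 h
Reagents that add atoms: none
Why: Proposed new method: iridium–bisphosphine asymmetric hydrogenation of a 2-oxo-1,2,3,4-tetrahydroquinolizinium bromide, twice in one macrocycle; stepwise hydride/proton transfer first saturates C6–C8 and leaves a hexahydro iminium (the protonated vinylogous amide, N5=C9a) whose C9 epimerises rapidly through the dienamine, so the final chiral Ir–H delivery to C9a, anti to the C9 chain, is a dynamic kinetic resolution that sets C9a (R) and C9 (S) together and cis (H9 cis to H9a), while the stoichiometric HBr keeps the iminium available and the product amine protonated; the closest known reactions are the Ir/diphosphine hydrogenation of N-benzyl-2-substituted pyridinium bromides and the cis-selective dynamic-kinetic hydrogenation of 2,3-disubstituted quinolines, neither shown on a ring-fused pyridinium carrying a β-keto group; K2CO3/MeOH then enolises only C1 and C3 and brings the C1 chain and the 3-methyl group equatorial (1R,3S), and because the two rings are reduced independently under catalyst control the main minor product is the chromatographically separable meso diastereomer.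

**Compound list**

1 | 3-bromo-2-methylpyridine | Cc1ncccc1Br | starting material
2 | 5-chloropent-1-ene | C=CCCCCl | starting material
3 | B-(5-chloropentyl)-9-borabicyclo[3.3.1]nonane | ClCCCCCB1C2CCCC1CCC2 | intermediate
4 | 3-(5-chloropentyl)-2-methylpyridine | Cc1ncccc1CCCCCCl | intermediate
5 | [3-(5-chloropentyl)pyridin-2-yl]methyllithium (picolyllithium) | [Li]Cc1ncccc1CCCCCCl | intermediate
6 | lithiated linear head-to-tail dimer: {3-[6-(3-(5-chloropentyl)pyridin-2-yl)hexyl]pyridin-2-yl}methyllithium | [Li]Cc1ncccc1CCCCCCc1ncccc1CCCCCCl | intermediate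
7 | head-to-tail [6.6](2,3)pyridinophane: 16-membered carbocycle in which two hexamethylene chains each run from C2 of one pyridine to C3 of the other | c1ccc2c(n1)CCCCCCc1cccnc1CCCCCC2 | intermediate
8 | methacryloyl chloride | C=C(C)C(Cl)=O | starting material
9 | N,O-dimethylhydroxylamine hydrochloride | CNOC.Cl | starting material
10 | N-methoxy-N-methylmethacrylamide | C=C(C)C(=O)N(C)OC | intermediate
11 | dilithio pyridinophane: 7 lithiated at both CH2 groups attached to pyridine C2 | c1ccc2c(n1)C([Li])CCCCCc1cccnc1C([Li])CCCCC2 | intermediate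
12 | bis(lithium hemiaminal): tetrahedral adduct of 11 with two molecules of 10 (diastereomer mixture) | c1ccc2c(n1)C(C(O[Li])(N(C)OC)C(C)=C)CCCCCc1cccnc1C(C(O[Li])(N(C)OC)C(C)=C)CCCCC2 | intermediate
13 | bis(isopropenyl ketone): 7 carrying a methacryloyl group on each CH attached to pyridine C2 (diastereomer mixture) | c1ccc2c(n1)C(C(=O)C(C)=C)CCCCCc1cccnc1C(C(=O)C(C)=C)CCCCC2 | intermediate
14 | bis(vinylogous amide): macrocyclic bis(3-methyl-3,4-dihydro-2H-quinolizin-2-one), C1=C9a in each unit, C1 of each unit joined to C9 of the other by (CH2)5 (C3 epimer mixture) | CC1CN2C=CC=C3C2=C(C1=O)CCCCCC1=CC=CN2CC(C)C(=O)C(CCCCC3)=C12 | intermediate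
15 | macrocyclic bis(3-methyl-2-oxo-1,2,3,4-tetrahydroquinolizin-5-ium) dibromide, same connectivity (C1 and C3 epimer mixture) | CC1C[n+]2cccc3c2C(C1=O)CCCCCc1ccc[n+]2CC(C)C(=O)C(CCCCC3)c12.[Br-].[Br-] | intermediate
16 | bis(hydrobromide) of the hydrogenation product: (9S,9aR) in each quinolizidin-2-one unit, C1 and C3 as epimer mixtures | CC1CN2CCC[C@@H]3CCCCCC4C(=O)C(C)CN5CCC[C@H](CCCCCC(C1=O)[C@@H]32)[C@H]45.Br.Br | intermediate
17 | CNP0268544.6: C2-symmetric bis(3-methylquinolizidin-2-one), C1 of each unit joined to C9 of the other by (CH2)5 (16-membered carbocycle); each unit (1R,3S,9S,9aR), H1 trans to H9a, H3 cis to H1, H9 cis to H9a | C[C@H]1CN2CCC[C@@H]3CCCCC[C@H]4C(=O)[C@@H](C)CN5CCC[C@H](CCCCC[C@@H](C1=O)[C@@H]32)[C@H]45 | target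

**Step count**

Total steps: 5. Longest linear sequence: 4 (steps 1, 2, 4, 5).

**Three steps most likely to fail**

Step 5 (the proposed new hydrogenation). It may stall at the hexahydro vinylogous amide, give low enantioselectivity, or touch the ketone. The fallback uses known chemistry, sets out from 15 and comes back at 17. Salt 15 is hydrogenated over PtO2 (H2, 4 bar, MeOH, 23 °C; classical all-cis reduction of pyridinium salts) to the stereorandom bis(hydrobromide) F9 (cis H9/H9a in each ring, racemic plus meso). K2CO3/MeOH equilibration of C1 and C3 and chromatographic removal of the meso isomer give the racemic C2-symmetric diastereomer F10. Classical resolution by crystallisation with O,O'-di-p-toluoyltartaric acid, its enantiomer chosen to bring 17 out of solution, gives the di-p-toluoyltartrate salt of 17 F11. Aqueous NaOH then liberates 17.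

Step 2 (cyclodimerisation). Eight-membered monomer closure and oligomers may dominate. The fallback sets out from 1 and comes back at 7. Compound 1 is deprotonated with LDA at −78 °C to (3-bromopyridin-2-yl)methyllithium F1 and alkylated with 5-bromopent-1-ene to give 3-bromo-2-(hex-5-en-1-yl)pyridine F2. B-alkyl Suzuki coupling of F2 with borane 3 (conditions of step 1) gives 3-(5-chloropentyl)-2-(hex-5-en-1-yl)pyridine F3. A second portion of F1 displaces the chloride of F3 to give 3-bromo-2-{6-[2-(hex-5-en-1-yl)pyridin-3-yl]hexyl}pyridine F4. Hydroboration of F4 with 9-BBN gives the B-alkyl-9-BBN derivative of F4 F5, which is closed at high dilution (0.002 M) by intramolecular B-alkyl Suzuki coupling (Pd(dppf)Cl2, aq. K3PO4, THF/DMF, 60 °C) to 7. The two chains are built one after the other, and the ring-closing sp2–sp3 bond can only give the 16-membered ring.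

Step 4 (acylation and C–N ring closure). The picolyl anion may add 1,4 to the methacrylamide or start its oligomerisation, and free enone 13 may polymerise. The fallback sets out from 7 and 10 and comes back at 13, which then closes to 14 and is salted to 15 as in step 4. Amide 10 is first treated with dimethylamine (aza-Michael addition, MeOH, 23 °C) to give 3-(dimethylamino)-N-methoxy-N,2-dimethylpropanamide F6. Acylation of dilithio compound 11 with F6 gives the bis(lithium hemiaminal) of the amino amide F7 and, after aqueous work-up, the bis(Mannich-base ketone) F8, which carries no Michael acceptor and can be purified. Heating F8 in AcOH/MeOH at 70 °C expels dimethylamine (retro-Michael, amine exchange) and releases 13 at low stationary concentration.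

**Further compounds**

F1 | step 2 | (3-bromopyridin-2-yl)methyllithium | [Li]Cc1ncccc1Br
F2 | step 2 | 3-bromo-2-(hex-5-en-1-yl)pyridine | C=CCCCCc1ncccc1Br
F3 | step 2 | 3-(5-chloropentyl)-2-(hex-5-en-1-yl)pyridine | C=CCCCCc1ncccc1CCCCCCl
F4 | step 2 | 3-bromo-2-{6-[2-(hex-5-en-1-yl)pyridin-3-yl]hexyl}pyridine | C=CCCCCc1ncccc1CCCCCCc1ncccc1Br
F5 | step 2 | B-alkyl-9-BBN derivative of F4 (boron on the terminal carbon of the former hexenyl chain) | Brc1cccnc1CCCCCCc1cccnc1CCCCCCB1C2CCCC1CCC2
F6 | step 4 | 3-(dimethylamino)-N-methoxy-N,2-dimethylpropanamide | CN(C)CC(C)C(=O)N(C)OC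
F7 | step 4 | bis(lithium hemiaminal) from 11 and two molecules of F6 (diastereomer mixture) | c1ccc2c(n1)C(C(O[Li])(N(C)OC)C(C)CN(C)C)CCCCCc1cccnc1C(C(O[Li])(N(C)OC)C(C)CN(C)C)CCCCC2
F8 | step 4 | bis(Mannich-base ketone): 7 carrying a 3-(dimethylamino)-2-methylpropanoyl group on each CH attached to pyridine C2 (diastereomer mixture) | c1ccc2c(n1)C(C(=O)C(C)CN(C)C)CCCCCc1cccnc1C(C(=O)C(C)CN(C)C)CCCCC2
F9 | step 5 | stereorandom bis(hydrobromide) of the hydrogenation product (cis H9/H9a in each ring, racemic plus meso, C1 and C3 mixed) | CC1CN2CCCC3CCCCCC4C(=O)C(C)CN5CCCC(CCCCCC(C1=O)C32)C45.Br.Br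
F10 | step 5 | racemate of the C2-symmetric diastereomer (17 with its mirror image, 1:1) | C[C@H]1CN2CCC[C@@H]3CCCCC[C@H]4C(=O)[C@@H](C)CN5CCC[C@H](CCCCC[C@@H](C1=O)[C@@H]32)[C@H]45.C[C@@H]1CN2CCC[C@H]3CCCCC[C@@H]4C(=O)[C@H](C)CN5CCC[C@@H](CCCCC[C@H](C1=O)[C@H]32)[C@@H]45
F11 | step 5 | salt of 17 with enantiopure O,O'-di-p-toluoyltartaric acid (1:1; the SMILES omits the stereocentres of the acid) | C[C@H]1CN2CCC[C@@H]3CCCCC[C@H]4C(=O)[C@@H](C)CN5CCC[C@H](CCCCC[C@@H](C1=O)[C@@H]32)[C@H]45.OC(=O)C(OC(=O)c1ccc(C)cc1)C(OC(=O)c1ccc(C)cc1)C(O)=O
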